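**Retrosynthetic overview**
1. The target comes from its 4',5-di-O-benzyl ether by hydrogenolysis. The two sulfates are put on just before that, on the only two free hydroxyls (3-OH and 3'-OH), which are unmasked from MOM ethers.
2. The 5-O-benzyl group comes from a 5-fluoride by SNAr with benzyl alkoxide on the finished chromone.
3. Ring C (the pyranone) is the only ring made. Its O1–C8a bond is formed by intramolecular SNAr of a 2-alkoxy-1,3-diketone enolate. The feature used is that in ring A, C5 and C8a both flank C4a (the carbon carrying C4=O) and are both meta to C7–OMe. Ring A is therefore a 2,6-difluoro-4-methoxybenzoyl unit with two equivalent C–F bonds: one becomes C8a–O1, the other C5–O.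
4. The diketone comes from C-aroylation of an α-MOM-oxy ketone (3,5-difluoroanisole lithiated between the fluorines, plus a MOM-glycolic Weinreb amide) with 4-benzyloxy-3-MOM-oxybenzoyl chloride (from 3,4-dihydroxybenzaldehyde).
5. Rings A and B are bought.

Key step: step 9

Remark: the target has no stereocentre, so no enantiocontrol is needed; the sulfate esters are drawn as free acids as in the target, but would be handled as trialkylammonium salts until the final H+ exchange, and the free acid should be kept cold.

**Route**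

Step 1
Reactants: 1 methyl glycolate
Product: 2 methyl 2-(methoxymethoxy)acetate
Conditions: MOMCl, i-Pr2NEt, CH2Cl2, 0 °C → rt
Reagents that add atoms: chloromethyl methyl ether, COCCl
Why: O-alkylation of the primary alcohol with MOMCl and Hünig's base (MOM protection) is routine and the ester is inert to it.

Step 2
Reactants: 2 methyl 2-(methoxymethoxy)acetate
Product: 3 N-methoxy-2-(methoxymethoxy)-N-methylacetamide
Conditions: MeNHOMe·HCl, i-PrMgCl, THF, −20 → 0 °C
Reagents that add atoms: N,O-dimethylhydroxylamine hydrochloride, CNOC.Cl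
Why: Direct ester-to-Weinreb-amide aminolysis by the chloromagnesium amide made in situ; the acetal is stable to the basic medium.

Step 3
Reactants: 4 3,5-difluoroanisole; 3 N-methoxy-2-(methoxymethoxy)-N-methylacetamide
Product: 7 1-(2,6-difluoro-4-methoxyphenyl)-2-(methoxymethoxy)ethan-1-one, via aryllithium 5 (not isolated), via lithium hemiaminal adduct 6 (not isolated)
Conditions: n-BuLi, THF, −78 °C; then 3, −78 → −20 °C; aq. NH4Cl
Reagents that add atoms: none
Why: Directed ortho-lithiation removes the most acidic proton, the one between the two fluorines, the aryllithium is stable at −78 °C, and the chelated Weinreb adduct should prevent over-addition and release the ketone only on quench (Weinreb ketone synthesis).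

Step 4
Reactants: 8 3,4-dihydroxybenzaldehyde
Product: 9 4-(benzyloxy)-3-hydroxybenzaldehyde
Conditions: BnBr (1.0 equiv), NaHCO3, NaI (cat.), DMF, 40 °C
Reagents that add atoms: benzyl bromide, BrCc1ccccc1
Why: Regioselective Williamson etherification: the 4-OH, para to the formyl group, is the more acidic phenol, so a weak base and one equivalent of halide should alkylate O4 only.

Step 5
Reactants: 9 4-(benzyloxy)-3-hydroxybenzaldehyde
Product: 10 4-(benzyloxy)-3-(methoxymethoxy)benzaldehyde
Conditions: MOMCl, i-Pr2NEt, CH2Cl2, 0 °C → rt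
Reagents that add atoms: chloromethyl methyl ether, COCCl
Why: MOM protection of the remaining phenol gives a 3'-oxygen mask that is orthogonal to the benzyl ether; aldehyde and benzyl ether are untouched.

Step 6
Reactants: 10 4-(benzyloxy)-3-(methoxymethoxy)benzaldehyde
Product: 11 4-(benzyloxy)-3-(methoxymethoxy)benzoic acid
Conditions: NaClO2, NaH2PO4, 2-methyl-2-butene, t-BuOH/H2O, rt
Reagents that add atoms: sodium chlorite, [Na+].[O-]Cl=O
Why: Pinnick oxidation at buffered pH converts the aldehyde to the acid without harming the benzyl or MOM ether, and the alkene scavenges HOCl so the electron-rich ring is not chlorinated.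

Step 7
Reactants: 11 4-(benzyloxy)-3-(methoxymethoxy)benzoic acid
Product: 12 4-(benzyloxy)-3-(methoxymethoxy)benzoyl chloride
Conditions: 1-chloro-N,N,2-trimethylprop-1-en-1-amine (Ghosez reagent), CH2Cl2, 0 °C → rt; concentrate, use crude
Reagents that add atoms: 1-chloro-N,N,2-trimethylprop-1-en-1-amine, CC(C)=C(Cl)N(C)C
Why: The α-chloroenamine makes the acid chloride under neutral conditions and gives only a neutral amide, no HCl, so the acid-labile MOM ether should survive.

Step 8
Reactants: 7 1-(2,6-difluoro-4-methoxyphenyl)-2-(methoxymethoxy)ethan-1-one; 12 4-(benzyloxy)-3-(methoxymethoxy)benzoyl chloride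
Product: 14 1-[4-(benzyloxy)-3-(methoxymethoxy)phenyl]-3-(2,6-difluoro-4-methoxyphenyl)-2-(methoxymethoxy)propane-1,3-dione (racemic at C2, in equilibrium with its enols), via lithium enolate 13 (not isolated)
Conditions: LiHMDS (2.2 equiv), THF, −78 °C; then 12, −78 → 0 °C; aq. NH4Cl
Reagents that add atoms: none
Why: Crossed-Claisen C-aroylation of the chelated lithium Z-enolate of an α-alkoxy ketone with an aroyl chloride; the second equivalent of base deprotonates the more acidic diketone as it forms, and the lithium counter-ion and low temperature keep the C–F bonds intact at this stage.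

Step 9
Reactants: 14 1-[4-(benzyloxy)-3-(methoxymethoxy)phenyl]-3-(2,6-difluoro-4-methoxyphenyl)-2-(methoxymethoxy)propane-1,3-dione
Product: 16 2-[4-(benzyloxy)-3-(methoxymethoxy)phenyl]-5-fluoro-7-methoxy-3-(methoxymethoxy)-4H-chromen-4-one, via potassium enolate 15 (not isolated)
Conditions: K2CO3 (anhydrous), DMF, 60 °C
Reagents that add atoms: none
Why: Carbonate deprotonates the diketone at C2 to give enolate 15, whose B-ring-side oxygen adds to a fluorine-bearing ring-A carbon ortho to the aroyl carbonyl; the Meisenheimer anion is delocalised onto that carbonyl and expels fluoride (addition–elimination SNAr), forming O1–C8a. The closest known reaction type is the base-mediated cyclisation of 1-(2-fluoroaryl)-1,3-diketones and 2,6-difluorobenzoyl acetates to chromones, flavones and 5-fluoro-4-quinolones. Ring C closes as a six-membered ring by O-attack on an aromatic sp2 carbon (formally 6-exo-trig), and no stereocentre is formed, since the racemic C2 of 14 becomes the sp2 C3 of 16. The step needs O- over C-cyclisation and a single site of attack: C-attack or attack by the A-ring-side oxygen would require a four-membered ring, and the two C–F bonds are interchanged by rotation about the aryl–carbonyl bond, so either closure gives the same product. The 7-OMe group is meta to both C–F carbons and so does not feed electron density to them, and the fluoride that remains sits peri to C4=O and stays activated for step 10. Dry carbonate in DMF at moderate temperature is chosen to avoid retro-Claisen cleavage of the diketone and amine formation from the solvent.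

Step 10
Reactants: 16 2-[4-(benzyloxy)-3-(methoxymethoxy)phenyl]-5-fluoro-7-methoxy-3-(methoxymethoxy)-4H-chromen-4-one
Product: 17 5-(benzyloxy)-2-[4-(benzyloxy)-3-(methoxymethoxy)phenyl]-7-methoxy-3-(methoxymethoxy)-4H-chromen-4-one
Conditions: BnOH, NaH, THF/DMF, 0 °C → rt
Reagents that add atoms: benzyl alcohol, OCc1ccccc1
Why: Intermolecular SNAr: C5–F is ortho to C4a, which carries the C4 carbonyl, so benzyloxide addition gives a carbonyl-stabilised Meisenheimer anion and fluoride is the only leaving group; addition at C2 of the pyranone is reversible, whereas fluoride loss is not.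

Step 11
Reactants: 17 5-(benzyloxy)-2-[4-(benzyloxy)-3-(methoxymethoxy)phenyl]-7-methoxy-3-(methoxymethoxy)-4H-chromen-4-one
Product: 18 5-(benzyloxy)-2-[4-(benzyloxy)-3-hydroxyphenyl]-3-hydroxy-7-methoxy-4H-chromen-4-one
Conditions: HCl (1.25 M in MeOH), THF, 40 °C
Reagents that add atoms: none
Why: Acid-catalysed acetal exchange removes both MOM groups, while benzyl and methyl ethers should tolerate dilute methanolic HCl; any partial loss of the peri 5-O-benzyl group would be harmless, since a chelated 5-OH is the target function and is inert to sulfation.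

Step 12
Reactants: 18 5-(benzyloxy)-2-[4-(benzyloxy)-3-hydroxyphenyl]-3-hydroxy-7-methoxy-4H-chromen-4-one
Product: 19 5-(benzyloxy)-2-[4-(benzyloxy)-3-(sulfooxy)phenyl]-7-methoxy-4-oxo-4H-chromen-3-yl hydrogen sulfate (handled as its trialkylammonium salt, drawn as the free acid)
Conditions: SO3·NMe3 (excess), Et3N, DMF, 60 °C
Reagents that add atoms: sulfur trioxide–trimethylamine complex, C[N+](C)(C)S(=O)(=O)[O-]
Why: O-sulfation of phenolic and enolic hydroxyls with an SO3–amine complex; only the 3-OH and 3'-OH are free, so excess reagent should drive both to the sulfate monoesters, with 5-O and 4'-O blocked as benzyl ethers.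

Step 13
Reactants: 19 5-(benzyloxy)-2-[4-(benzyloxy)-3-(sulfooxy)phenyl]-7-methoxy-4-oxo-4H-chromen-3-yl hydrogen sulfate
Product: 20 5-hydroxy-2-[4-hydroxy-3-(sulfooxy)phenyl]-7-methoxy-4-oxo-4H-chromen-3-yl hydrogen sulfate
Conditions: H2 (1 atm), 10% Pd/C, MeOH/H2O, rt; then Dowex 50W (H+), 0 °C; freeze-dry
Reagents that add atoms: none
Why: Catalytic hydrogenolysis cleaves both benzyl aryl ethers, whereas aryl sulfate monoesters and the chromone C2=C3 bond are not reduced over Pd/C at 1 atm, and cold H+ exchange should release the free acid.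

**Compound list**
1 | methyl glycolate | OCC(=O)OC | starting material
2 | methyl 2-(methoxymethoxy)acetate | COCOCC(=O)OC | intermediate
3 | N-methoxy-2-(methoxymethoxy)-N-methylacetamide | COCOCC(=O)N(C)OC | intermediate
4 | 3,5-difluoroanisole | COc1cc(F)cc(F)c1 | starting material
5 | (2,6-difluoro-4-methoxyphenyl)lithium (formed in situ) | [Li]c1c(F)cc(OC)cc1F | intermediate
6 | lithium 1-(2,6-difluoro-4-methoxyphenyl)-1-[methoxy(methyl)amino]-2-(methoxymethoxy)ethan-1-olate (racemic, formed in situ) | COCOCC(O[Li])(N(C)OC)c1c(F)cc(OC)cc1F | intermediate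
7 | 1-(2,6-difluoro-4-methoxyphenyl)-2-(methoxymethoxy)ethan-1-one | COCOCC(=O)c1c(F)cc(OC)cc1F | intermediate
8 | 3,4-dihydroxybenzaldehyde | O=Cc1ccc(O)c(O)c1 | starting material
9 | 4-(benzyloxy)-3-hydroxybenzaldehyde | O=Cc1ccc(OCc2ccccc2)c(O)c1 | intermediate
10 | 4-(benzyloxy)-3-(methoxymethoxy)benzaldehyde | COCOc1cc(C=O)ccc1OCc1ccccc1 | intermediate
11 | 4-(benzyloxy)-3-(methoxymethoxy)benzoic acid | COCOc1cc(C(=O)O)ccc1OCc1ccccc1 | intermediate
12 | 4-(benzyloxy)-3-(methoxymethoxy)benzoyl chloride | COCOc1cc(C(Cl)=O)ccc1OCc1ccccc1 | intermediate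
13 | lithium (Z)-1-(2,6-difluoro-4-methoxyphenyl)-2-(methoxymethoxy)ethen-1-olate (formed in situ) | COCO/C=C(\O[Li])c1c(F)cc(OC)cc1F | intermediate
14 | 1-[4-(benzyloxy)-3-(methoxymethoxy)phenyl]-3-(2,6-difluoro-4-methoxyphenyl)-2-(methoxymethoxy)propane-1,3-dione (racemic) | COc1cc(F)c(C(=O)C(OCOC)C(=O)c2ccc(OCc3ccccc3)c(OCOC)c2)c(F)c1 | intermediate
15 | potassium enolate of 14, B-ring-side enolate form (formed in situ) | COc1cc(F)c(C(=O)C(OCOC)=C([O-])c2ccc(OCc3ccccc3)c(OCOC)c2)c(F)c1.[K+] | intermediate
16 | 2-[4-(benzyloxy)-3-(methoxymethoxy)phenyl]-5-fluoro-7-methoxy-3-(methoxymethoxy)-4H-chromen-4-one | COc1cc(F)c2c(=O)c(OCOC)c(-c3ccc(OCc4ccccc4)c(OCOC)c3)oc2c1 | intermediate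
17 | 5-(benzyloxy)-2-[4-(benzyloxy)-3-(methoxymethoxy)phenyl]-7-methoxy-3-(methoxymethoxy)-4H-chromen-4-one | COc1cc(OCc5ccccc5)c2c(=O)c(OCOC)c(-c3ccc(OCc4ccccc4)c(OCOC)c3)oc2c1 | intermediate
18 | 5-(benzyloxy)-2-[4-(benzyloxy)-3-hydroxyphenyl]-3-hydroxy-7-methoxy-4H-chromen-4-one | COc1cc(OCc5ccccc5)c2c(=O)c(O)c(-c3ccc(OCc4ccccc4)c(O)c3)oc2c1 | intermediate
19 | 5-(benzyloxy)-2-[4-(benzyloxy)-3-(sulfooxy)phenyl]-7-methoxy-4-oxo-4H-chromen-3-yl hydrogen sulfate | COc1cc(OCc5ccccc5)c2c(=O)c(OS(=O)(=O)O)c(-c3ccc(OCc4ccccc4)c(OS(=O)(=O)O)c3)oc2c1 | intermediate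
20 | 5-hydroxy-2-[4-hydroxy-3-(sulfooxy)phenyl]-7-methoxy-4-oxo-4H-chromen-3-yl hydrogen sulfate | COc1cc(O)c2c(=O)c(OS(=O)(=O)O)c(-c3ccc(O)c(OS(=O)(=O)O)c3)oc2c1 | target

**Totals**
Total step count: 13. Longest linear sequence: 10 steps (steps 4–13, from 3,4-dihydroxybenzaldehyde); the A-ring branch (steps 1–3) joins at step 8.

**Steps most likely to fail**

Step 9 (key ring closure). The 2-alkoxy-1,3-diketone may undergo retro-Claisen cleavage, or its hindered, fully substituted enolate may add too slowly to the twisted difluoroaroyl ring for closure to compete. The fallback moves the 3-oxygen to after ring closure, so that the SNAr substrate is a plain, fully enolised diketone. It sets out from 4 (through aryllithium 5) and 12 and returns at 18.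
- Aryllithium 5 is acylated with N-methoxy-N-methylacetamide (THF, −78 °C) to give 1-(2,6-difluoro-4-methoxyphenyl)ethan-1-one F1.
- Its lithium enolate (LiHMDS, THF, −78 °C) is aroylated with 12 to give 1-[4-(benzyloxy)-3-(methoxymethoxy)phenyl]-3-(2,6-difluoro-4-methoxyphenyl)propane-1,3-dione F2.
- K2CO3 in DMF should close this to 2-[4-(benzyloxy)-3-(methoxymethoxy)phenyl]-5-fluoro-7-methoxy-4H-chromen-4-one F3.
- Benzyl alkoxide exchange as in step 10 gives 5-(benzyloxy)-2-[4-(benzyloxy)-3-(methoxymethoxy)phenyl]-7-methoxy-4H-chromen-4-one F4.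
- Dimethyldioxirane (acetone/CH2Cl2, 0 °C) epoxidises C2=C3 to the racemic 2,3-epoxide of 5-(benzyloxy)-2-[4-(benzyloxy)-3-(methoxymethoxy)phenyl]-7-methoxychroman-4-one F5.
- Methanolic HCl opens the epoxide to the 3-hydroxyflavone (loss of H-3 from the O1-stabilised C2 cation) and removes the 3'-MOM group in the same operation, giving 18.

Step 10 (fluoride-to-benzyloxy exchange). Benzyl alkoxide may add to C2 of the pyranone, with ring opening and degradation, faster than it displaces the 5-fluoride, or the substitution may stall. The fallback puts the benzyloxy group on ring A before ring closure. It sets out from 7 and returns at 17.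
- 7 with BnOH and KOt-Bu (THF, 0 °C) undergoes a single SNAr, the first alkoxy group deactivating the ring to a second one, and gives 1-[2-(benzyloxy)-6-fluoro-4-methoxyphenyl]-2-(methoxymethoxy)ethan-1-one F6.
- LiHMDS and then 12, as in step 8, give 1-[2-(benzyloxy)-6-fluoro-4-methoxyphenyl]-3-[4-(benzyloxy)-3-(methoxymethoxy)phenyl]-2-(methoxymethoxy)propane-1,3-dione F7.
- K2CO3 in DMF closes the ring through the one remaining C–F bond, to which both ring-A oxygens are meta, and gives 17 directly.

Step 8 (C-aroylation). The enolate may be acylated on oxygen (enol ester) or twice, or the MOM-bearing acid chloride may decompose before it reacts. The fallback replaces acylation by aldol addition and oxidation. It sets out from 7 (as enolate 13) and 10 and returns at 14.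
- Enolate 13 adds to aldehyde 10 at −78 °C to give 3-[4-(benzyloxy)-3-(methoxymethoxy)phenyl]-1-(2,6-difluoro-4-methoxyphenyl)-3-hydroxy-2-(methoxymethoxy)propan-1-one F8, as a mixture of diastereomers that does not matter.
- Dess–Martin periodinane (NaHCO3, CH2Cl2, rt) oxidises the β-hydroxy ketone to 14.

**Further compounds**
F1 | step 9 | 1-(2,6-difluoro-4-methoxyphenyl)ethan-1-one | CC(=O)c1c(F)cc(OC)cc1F
F2 | step 9 | 1-[4-(benzyloxy)-3-(methoxymethoxy)phenyl]-3-(2,6-difluoro-4-methoxyphenyl)propane-1,3-dione | COc1cc(F)c(C(=O)CC(=O)c2ccc(OCc3ccccc3)c(OCOC)c2)c(F)c1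
F3 | step 9 | 2-[4-(benzyloxy)-3-(methoxymethoxy)phenyl]-5-fluoro-7-methoxy-4H-chromen-4-one | COc1cc(F)c2c(=O)cc(-c3ccc(OCc4ccccc4)c(OCOC)c3)oc2c1
F4 | step 9 | 5-(benzyloxy)-2-[4-(benzyloxy)-3-(methoxymethoxy)phenyl]-7-methoxy-4H-chromen-4-one | COc1cc(OCc5ccccc5)c2c(=O)cc(-c3ccc(OCc4ccccc4)c(OCOC)c3)oc2c1
F5 | step 9 | 2,3-epoxide of 5-(benzyloxy)-2-[4-(benzyloxy)-3-(methoxymethoxy)phenyl]-7-methoxychroman-4-one (racemic) | COc1cc(OCc2ccccc2)c3c(c1)OC4(c5ccc(OCc6ccccc6)c(OCOC)c5)OC4C3=O
F6 | step 10 | 1-[2-(benzyloxy)-6-fluoro-4-methoxyphenyl]-2-(methoxymethoxy)ethan-1-one | COCOCC(=O)c1c(F)cc(OC)cc1OCc1ccccc1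
F7 | step 10 | 1-[2-(benzyloxy)-6-fluoro-4-methoxyphenyl]-3-[4-(benzyloxy)-3-(methoxymethoxy)phenyl]-2-(methoxymethoxy)propane-1,3-dione | COc1cc(F)c(C(=O)C(OCOC)C(=O)c2ccc(OCc3ccccc3)c(OCOC)c2)c(OCc4ccccc4)c1
F8 | step 8 | 3-[4-(benzyloxy)-3-(methoxymethoxy)phenyl]-1-(2,6-difluoro-4-methoxyphenyl)-3-hydroxy-2-(methoxymethoxy)propan-1-one | COc1cc(F)c(C(=O)C(OCOC)C(O)c2ccc(OCc3ccccc3)c(OCOC)c2)c(F)c1
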